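## Structural features

The target is a flavonol: a 4H-chromen-4-one in which the benzo ring A and the pyranone ring C share the C4a–C8a bond, with a 3,4-dihydroxyphenyl ring B joined to C2 by a single C2–C1' bond and a hydroxyl on C3. Ring A is hexasubstituted: C5, C6, C7 and C8 carry OH, OMe, OH and OMe in unbroken sequence, and the other two carbons are the ring fusion. The molecule has no stereocentre, so no centres stand next to each other; the only stereocentres of the route (a racemic carbinol and a ring-fusion CH) are transient and are erased. The fragile parts are the catechol and the 3-hydroxy-4-pyranone enol (oxidised by air under base), the hydroquinone stage of ring A (oxidised to a 5,8-quinone), ring C (opened by nucleophiles at C2), and methyl ethers beside a chelating hydroxyl (cleaved by strong Lewis acids). The real difficulty is ring A: a fully substituted benzene whose four neighbouring oxygens must be told apart in pairs (O6 and O8 methylated, O5 and O7 free). The key step uses the fact that C5–C6–C7–C8 with their four oxygens correspond atom for atom to the four carbons of a squaric ester, while C4a=C8a corresponds to the enol-ether double bond (C5=C6) of a 3-alkoxy-2-aryl-4-pyranone, that is, of a ring C made beforehand. A cyclobutenone bound through its carbinol carbon (future C5) to the pyranone carbon α to the carbonyl (future C4a) then lacks only the C8–C8a bond to become ring A, and the two oxygens that emerge as hydroxyls differ because only O5–H is chelated to the C4 carbonyl.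

## Logic of the disconnections

19 from 18. The last cut removes four O–alkyl bonds at once: the three benzyl–oxygen bonds at O3, O3' and O4' and the isopropyl–oxygen bond at O7. This keeps every oxidisable phenol masked until the end and leaves the two methyl ethers as the only permanent O-substituents. A boron halide strong enough for the isopropyl ether would not spare benzyl ethers, so the two cleavages are merged into one operation. The forward step must not touch the methyl ethers beside the chelated O5.

18 from 17. The O8–CH3 bond is cut. O8 is the oxygen that ring formation leaves as a free phenol, whereas O5–H is locked in a hydrogen bond to the C4 carbonyl, so telling four oxygens apart is reduced to one mono-alkylation. The forward step has to run under mild base and without air, because 17 is a hydroquinone.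

17 from 14. The C8–C8a bond is cut and ring A is opened; retro-tautomerisation leads through 16 to 15, and ring closure of 15 to the four-membered ring gives 14. This is the strategic cut: a hexasubstituted benzene is exchanged for a four-membered ring hung on ring C, at no stereochemical cost because the carbinol centre of 14 is destroyed. The forward step demands outward rotation of the hydroxyl, closure of the ketene carbon onto the pyranone carbon next to the ring oxygen, and exclusion of oxygen.

14 from 9 and 12. The bond between the carbinol carbon (future C5) and the pyranone carbon α to the carbonyl (future C4a) is cut. This is the convergent cut, separating the ring B/ring C half from the four-carbon precursor of ring A. The forward step needs a carbanion at the pyranone α-carbon, made as 13 from 9, and its addition to that carbonyl of 12 which lies next to the methoxy-bearing carbon.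

12 from 10. The two alkoxy C–O bonds are cut, back through 11. The two ether oxygens of ring A that must end differently (O6 methylated, O7 free) are thus differentiated on a C4 building block by two successive substitutions. The demand is clean mono-substitution in the first stage.

9 from 8. The C–I bond is cut. The halogen is the handle for the carbanion. The forward step must halogenate the pyranone α-carbon and leave the dialkoxyphenyl ring alone.

8 from 4 and 5. Ring C is opened at the bond from the ring oxygen to the unsubstituted CH and cut between the alkoxy-bearing carbon and the carbonyl carbon, through 7 and 6. This builds the 3-alkoxy-2-aryl-4-pyranone from an enolate and a three-carbon acyl donor in one operation and avoids an oxidative furan-to-pyranone route with halogen, which an electron-rich dialkoxyphenyl ring would not survive. The demand is C- over O-acylation and an acid-mediated closure that spares benzyl ethers.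

4 from 1 and 2. The aryl–carbonyl bond (future C1'–C2) is cut, through 3. Both pieces are simple and the α-oxygen of the future C3 is carried in from the start. The demand is a single addition to the acyl donor.

## Other disconnections considered

Alternative 1: The cut runs through C4a–C8a, so ring A is unfolded into the open-chain triketo ester methyl 8-(benzyloxy)-2,4-dimethoxy-3,5,7-trioxooctanoate A2.
- Forward key step: a base would deprotonate the methylene between the two terminal ketones, the enolate would attack the ester carbonyl (Claisen closure of a six-membered ring), and enolisation would aromatise the product to the acylphloroglucinol 2-(benzyloxy)-1-(2,4,6-trihydroxy-3,5-dimethoxyphenyl)ethan-1-one A1. Ring C would follow by aroylation with a ring B acid derivative, acyl shift and cyclodehydration.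
- In its favour: both methyl ethers are in place before the arene exists, so no oxygen of ring A has to be told from another afterwards. A1 is symmetric about the acyl axis, so either ortho hydroxyl closes ring C to the same flavonol. On both points it is better than the chosen plan, which depends on a regioselective addition to 12 and a chelation-controlled methylation.
- Against it: A2 has three ketones, an ester and two enolisable α-methoxy methines. Its assembly needs several iterative acylations with masking, it would be a mixture of enols and hemiketals, and lactonisation of the 3,5-diketo ester to a 4-hydroxy-2-pyranone or aldol closure compete with the Claisen mode. A1 is an air-sensitive free phloroglucinol on which ring C must still be built in several steps.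
- Comparison: both plans make ring A by ring closure, the alternative before ring C and the chosen plan after it. The Claisen closure is ionic, reversible and of a familiar type, an advantage in precedent over the pericyclic cascade on an untested partner. In step economy the alternative is expected to be clearly longer than the eight steps of the chosen plan because of the way to A2.

Alternative 2: The cuts are C3–C4 and O1–C2, so ring C is formed last from ketone 4 of the chosen route and a complete ring A, the salicylate acetonide 5,7-bis(benzyloxy)-6,8-dimethoxy-2,2-dimethyl-4H-1,3-benzodioxin-4-one A4.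
- Forward key step: the lithium enolate of 4 would attack the lactone carbonyl of A4, the adduct would collapse with loss of acetone to a 1,3-diketone with a free ortho phenol, and acid would close ring C by cyclodehydration to 3,5,7-tris(benzyloxy)-2-[3,4-bis(benzyloxy)phenyl]-6,8-dimethoxy-4H-chromen-4-one A3. One hydrogenolysis would finish.
- In its favour: ring C chemistry of this type is established for flavonols (better in precedent). Ring A arrives with its oxygen pattern fixed, so there is no regiochemical question (better). The end game is one neutral hydrogenolysis, milder than the Lewis acid deprotection of the chosen plan (better). Ketone 4 is shared (equal).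
- Against it: the difficulty is moved, not solved. A4 is a hexasubstituted benzene with alternating benzyloxy and methoxy groups and a carboxyl carbon, reachable only by a long series of aromatic substitutions. The enolate must also attack a carbonyl flanked by an ortho benzyloxy group and the acetal oxygen, a hindered and electron-rich acyl donor.
- Comparison: the alternative buys certainty in the key step at the price of a long linear synthesis of A4; the chosen plan makes the crowded ring in one isomerisation from a C4 unit but carries the risk of an unprecedented cyclisation. Counting the way to A4, the alternative is expected to be two or more steps longer.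

Alternative 3: The cuts are C4a–C4, O1–C8a and O1–C2; the pieces are the aryne precursor 5-(benzyloxy)-4,6-dimethoxy-2-(trimethylsilyl)-1,3-phenylene bis(trifluoromethanesulfonate) A6 and 3-[3,4-bis(benzyloxy)phenyl]prop-2-ynoic acid A7.
- Forward key step: fluoride would generate the aryne from A6, the carboxylate oxygen of A7 would add to the aryne carbon remote from the triflyloxy group, the aryl anion would take over the acyl carbon, and the freed phenoxide would add 6-endo to the ynone to give 7-(benzyloxy)-2-[3,4-bis(benzyloxy)phenyl]-6,8-dimethoxy-4-oxo-4H-chromen-5-yl trifluoromethanesulfonate A5.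
- In its favour: three bonds and ring C are formed in one operation from two fragments, which is better than the chosen key step in bonds per step. A6 is symmetric, so either triflate can leave. The remaining triflate is a masked O5.
- Against it: A5 has no oxygen on C3, so the flavone must still be hydroxylated at C3, and the triflate must be cleaved at sulfur without opening ring C. The aryne is flanked by the triflyloxy group on one side and a methoxy group on the other, which direct a nucleophile to opposite carbons, so the regiochemistry rests on one group out-directing the other; this is no more secure than the addition to 12 in the chosen plan (equal). A6 is again a hexasubstituted benzene that needs a long preparation.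
- Comparison: the alternative builds ring C around a finished ring A, the chosen plan builds ring A onto a finished ring C. Its polar aryne cascade has closer precedent than the pericyclic closure onto a pyranone. In step economy it is expected to be the longest of the four because of A6 and the two extra steps after the key step.

Key step: step 6

Remark: 14 and 16 are racemic and 7 is an enolisable racemate; all these centres are erased on the way, so the target needs no stereocontrol. Compounds 1, 2, 5 and 10 are taken as commercial.

## Route

Step 1
Reactants: 1 aryl bromide 4-bromo-1,2-bis(benzyloxy)benzene; 2 amide 2-(benzyloxy)-N-methoxy-N-methylacetamide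
Product: 4 ketone 2-(benzyloxy)-1-[3,4-bis(benzyloxy)phenyl]ethan-1-one, via arylmagnesium bromide 3 (not isolated)
Conditions: Mg, THF, 40 °C; then 2, −20 → 0 °C; 1 M HCl
Reagents that add atoms: none
Why: Grignard formation followed by Weinreb ketone synthesis; the magnesium chelate of the tetrahedral adduct holds until the acidic quench, so the ketone should not be attacked a second time.

Step 2
Reactants: 4 ketone 2-(benzyloxy)-1-[3,4-bis(benzyloxy)phenyl]ethan-1-one; 5 acid chloride (E)-3-ethoxyprop-2-enoyl chloride
Product: 8 pyranone 3-(benzyloxy)-2-[3,4-bis(benzyloxy)phenyl]-4H-pyran-4-one, via lithium enolate 6 (not isolated), via 1,3-diketone 7 (not isolated)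
Conditions: LiN(SiMe3)2 (2.2 equiv), THF, −78 °C; 5, −78 → −20 °C; aq. NH4Cl; crude 7, p-TsOH·H2O (cat.), PhMe, 60 °C
Reagents that add atoms: none
Why: Claisen-type C-acylation of the chelated (Z)-lithium enolate by the acid chloride, the second equivalent of base taking up the more acidic diketone; acid then brings about 6-endo oxa-Michael addition of the aryl ketone enol to the β-ethoxy enone and loss of ethanol, the usual closure of a 1,3,5-tricarbonyl equivalent to a 4-pyranone.

Step 3
Reactants: 8 pyranone 3-(benzyloxy)-2-[3,4-bis(benzyloxy)phenyl]-4H-pyran-4-one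
Product: 9 iodide 3-(benzyloxy)-2-[3,4-bis(benzyloxy)phenyl]-5-iodo-4H-pyran-4-one
Conditions: I2, pyridine, DMAP (cat.), CH2Cl2, rt, dark
Reagents that add atoms: iodine, II
Why: α-Iodination of a cyclic vinylogous ester: C5 is the only nucleophilic carbon of the pyranone (β to the ring oxygen, α to C=O) and is reached directly or by reversible amine addition at C6, iodination of the enolate and loss of the amine; iodine–pyridine does not iodinate alkoxyarenes, which should keep ring B untouched.

Step 4
Reactants: 10 squaric acid dichloride 3,4-dichlorocyclobut-3-ene-1,2-dione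
Product: 12 mixed squarate 3-methoxy-4-(propan-2-yloxy)cyclobut-3-ene-1,2-dione, via chloro ester 11 (not isolated)
Conditions: i-PrOH (1.0 equiv), CH2Cl2, 0 °C → rt; then MeOH (1.1 equiv), Et3N (2.1 equiv), −20 → 0 °C
Reagents that add atoms: propan-2-ol, CC(C)O; methanol, CO
Why: Two successive addition–eliminations on a vinylogous acid chloride; the first alkoxy group deactivates the remaining C–Cl, so mono-substitution by the less nucleophilic secondary alcohol should hold, and methanol with base then replaces the second chloride at low temperature before ester exchange sets in.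

Step 5
Reactants: 9 iodide 3-(benzyloxy)-2-[3,4-bis(benzyloxy)phenyl]-5-iodo-4H-pyran-4-one; 12 mixed squarate 3-methoxy-4-(propan-2-yloxy)cyclobut-3-ene-1,2-dione
Product: 14 carbinol racemic 4-[5-(benzyloxy)-6-[3,4-bis(benzyloxy)phenyl]-4-oxo-4H-pyran-3-yl]-4-hydroxy-3-methoxy-2-(propan-2-yloxy)cyclobut-2-en-1-one, via pyranonylmagnesium chloride 13 (not isolated)
Conditions: i-PrMgCl·LiCl (1.05 equiv), THF, −60 °C; cannulation into 12 (1.3 equiv), THF, −78 °C; aq. NH4Cl at −78 °C
Reagents that add atoms: none
Why: Iodine–magnesium exchange of an α-iodo-β-oxy enone is fast at low temperature, and the alkenyl Grignard adds 1,2 to a squarate carbonyl, the standard entry to 4-hydroxycyclobutenones. Attack is expected at the carbonyl beside the methoxy-bearing carbon, because the isopropyl group screens the oxygen of its own neighbouring carbonyl from magnesium coordination; inverse addition into excess 12 prevents double addition. The carbinol centre is formed racemic and needs no control, since step 6 destroys it.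

Step 6
Reactants: 14 carbinol racemic 4-[5-(benzyloxy)-6-[3,4-bis(benzyloxy)phenyl]-4-oxo-4H-pyran-3-yl]-4-hydroxy-3-methoxy-2-(propan-2-yloxy)cyclobut-2-en-1-one
Product: 17 hydroquinone 3-(benzyloxy)-2-[3,4-bis(benzyloxy)phenyl]-5,8-dihydroxy-6-methoxy-7-(propan-2-yloxy)-4H-chromen-4-one, via dienylketene 15 (not isolated), via 8aH-dienone 16 (not isolated)
Conditions: PhMe (degassed, 0.02 M), 110 °C, Ar
Reagents that add atoms: none
Why: Proposed new method: heating should open the cyclobutenone by conrotatory 4π cleavage of the bond between the carbonyl carbon and the carbinol carbon, the hydroxyl turning outward (donor-outward torquoselectivity) so that the pyranonyl group lies cis to the ketene in the (Z)-dienylketene 15. A thermal disrotatory 6π electrocyclisation should then join the ketene carbon (C8) to the unsubstituted pyranone carbon next to the ring oxygen (C8a), closing the six-membered carbocycle of ring A as the 8aH-dienone 16, and a proton shift from C8a to the C8 oxygen should aromatise it to 17. The closest known reaction type is the Moore ring expansion of 4-aryl- and 4-alkenyl-4-hydroxycyclobutenones to annulated hydroquinones; new here is that the 2π partner is the enol-ether double bond of a cross-conjugated 4-pyranone. No stereocentre results, since the carbinol centre becomes sp2 and the C8a centre of 16 is lost on tautomerisation. The step needs carbon–carbon closure to win over lactonisation to a butenolide, which the outward rotation secures because the hydroxyl is then trans to the ketene, and it needs the O6/O7 pattern, which is already fixed in 14. Oxygen is excluded so that the electron-rich hydroquinone is not oxidised to the 5,8-quinone.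

Step 7
Reactants: 17 hydroquinone 3-(benzyloxy)-2-[3,4-bis(benzyloxy)phenyl]-5,8-dihydroxy-6-methoxy-7-(propan-2-yloxy)-4H-chromen-4-one
Product: 18 methyl ether 3-(benzyloxy)-2-[3,4-bis(benzyloxy)phenyl]-5-hydroxy-6,8-dimethoxy-7-(propan-2-yloxy)-4H-chromen-4-one
Conditions: MeI (1.2 equiv), K2CO3 (1.5 equiv), acetone (degassed), rt, Ar
Reagents that add atoms: iodomethane, CI
Why: Williamson methylation; the 5-hydroxyl is tied in a six-membered hydrogen bond to C4=O and is much less nucleophilic, so a small excess of MeI with K2CO3 should alkylate O8 only.

Step 8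
Reactants: 18 methyl ether 3-(benzyloxy)-2-[3,4-bis(benzyloxy)phenyl]-5-hydroxy-6,8-dimethoxy-7-(propan-2-yloxy)-4H-chromen-4-one
Product: 19 target 3,5,7-trihydroxy-2-(3,4-dihydroxyphenyl)-6,8-dimethoxy-4H-chromen-4-one
Conditions: BCl3 (excess), C6HMe5, CH2Cl2, −78 → 0 °C; MeOH, then H2O
Reagents that add atoms: none
Why: Lewis acid ether cleavage: BCl3 should cleave the benzyl aryl ethers at low temperature (benzyl cations trapped by pentamethylbenzene) and the secondary alkyl aryl ether on warming, while methyl aryl ethers that are not peri to a carbonyl survive; the boron chelates are hydrolysed on work-up.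

## Compound list

1 | 4-bromo-1,2-bis(benzyloxy)benzene | Brc1ccc(OCc2ccccc2)c(OCc2ccccc2)c1 | starting material
2 | 2-(benzyloxy)-N-methoxy-N-methylacetamide | CON(C)C(=O)COCc1ccccc1 | starting material
3 | [3,4-bis(benzyloxy)phenyl]magnesium bromide | Br[Mg]c1ccc(OCc2ccccc2)c(OCc2ccccc2)c1 | intermediate
4 | 2-(benzyloxy)-1-[3,4-bis(benzyloxy)phenyl]ethan-1-one | O=C(COCc1ccccc1)c1ccc(OCc2ccccc2)c(OCc2ccccc2)c1 | intermediate
5 | (E)-3-ethoxyprop-2-enoyl chloride | CCO/C=C/C(Cl)=O | starting material
6 | lithium (Z)-2-(benzyloxy)-1-[3,4-bis(benzyloxy)phenyl]ethen-1-olate | [Li+].[O-]/C(=C\OCc1ccccc1)c1ccc(OCc2ccccc2)c(OCc2ccccc2)c1 | intermediate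
7 | (E)-2-(benzyloxy)-1-[3,4-bis(benzyloxy)phenyl]-5-ethoxypent-4-ene-1,3-dione (racemic, enolisable) | CCO/C=C/C(=O)C(OCc1ccccc1)C(=O)c1ccc(OCc2ccccc2)c(OCc2ccccc2)c1 | intermediate
8 | 3-(benzyloxy)-2-[3,4-bis(benzyloxy)phenyl]-4H-pyran-4-one | O=c1ccoc(-c2ccc(OCc3ccccc3)c(OCc3ccccc3)c2)c1OCc1ccccc1 | intermediate
9 | 3-(benzyloxy)-2-[3,4-bis(benzyloxy)phenyl]-5-iodo-4H-pyran-4-one | O=c1c(I)coc(-c2ccc(OCc3ccccc3)c(OCc3ccccc3)c2)c1OCc1ccccc1 | intermediate
10 | 3,4-dichlorocyclobut-3-ene-1,2-dione | O=C1C(=O)C(Cl)=C1Cl | starting material
11 | 3-chloro-4-(propan-2-yloxy)cyclobut-3-ene-1,2-dione | CC(C)OC1=C(Cl)C(=O)C1=O | intermediate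
12 | 3-methoxy-4-(propan-2-yloxy)cyclobut-3-ene-1,2-dione | COC1=C(OC(C)C)C(=O)C1=O | intermediate
13 | {5-(benzyloxy)-6-[3,4-bis(benzyloxy)phenyl]-4-oxo-4H-pyran-3-yl}magnesium chloride (LiCl complex) | Cl[Mg]c1coc(-c2ccc(OCc3ccccc3)c(OCc3ccccc3)c2)c(OCc2ccccc2)c1=O | intermediate
14 | racemic 4-[5-(benzyloxy)-6-[3,4-bis(benzyloxy)phenyl]-4-oxo-4H-pyran-3-yl]-4-hydroxy-3-methoxy-2-(propan-2-yloxy)cyclobut-2-en-1-one | O=C1C(OC(C)C)=C(OC)C1(O)c1coc(-c2ccc(OCc3ccccc3)c(OCc3ccccc3)c2)c(OCc2ccccc2)c1=O | intermediate
15 | (3Z)-4-[5-(benzyloxy)-6-[3,4-bis(benzyloxy)phenyl]-4-oxo-4H-pyran-3-yl]-4-hydroxy-3-methoxy-2-(propan-2-yloxy)buta-1,3-dien-1-one | O=C=C(OC(C)C)/C(OC)=C(/O)c1coc(-c2ccc(OCc3ccccc3)c(OCc3ccccc3)c2)c(OCc2ccccc2)c1=O | intermediate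
16 | racemic 3-(benzyloxy)-2-[3,4-bis(benzyloxy)phenyl]-5-hydroxy-6-methoxy-7-(propan-2-yloxy)-8aH-chromene-4,8-dione | O=C1C(OC(C)C)=C(OC)C(O)=C2C(=O)C(OCc3ccccc3)=C(c3ccc(OCc4ccccc4)c(OCc4ccccc4)c3)OC12 | intermediate
17 | 3-(benzyloxy)-2-[3,4-bis(benzyloxy)phenyl]-5,8-dihydroxy-6-methoxy-7-(propan-2-yloxy)-4H-chromen-4-one | COc1c(OC(C)C)c(O)c2oc(-c3ccc(OCc4ccccc4)c(OCc4ccccc4)c3)c(OCc3ccccc3)c(=O)c2c1O | intermediate
18 | 3-(benzyloxy)-2-[3,4-bis(benzyloxy)phenyl]-5-hydroxy-6,8-dimethoxy-7-(propan-2-yloxy)-4H-chromen-4-one | COc1c(OC(C)C)c(OC)c2oc(-c3ccc(OCc4ccccc4)c(OCc4ccccc4)c3)c(OCc3ccccc3)c(=O)c2c1O | intermediate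
19 | 3,5,7-trihydroxy-2-(3,4-dihydroxyphenyl)-6,8-dimethoxy-4H-chromen-4-one (3,5,7,3',4'-pentahydroxy-6,8-dimethoxyflavone) | COc1c(O)c(OC)c2oc(-c3ccc(O)c(O)c3)c(O)c(=O)c2c1O | target

Total step count: 8. Longest linear sequence: 7 steps (steps 1, 2, 3, 5, 6, 7, 8); step 4 is a one-step side branch.

## Least certain steps

Step 6 (key step). The most likely failure is that the ring opening runs but the 6π closure does not follow, because the pyranone carbon that must bond to the ketene is an electron-poor β-carbon of an enone. The ketene would then revert, and material would drain away through the minor inward-hydroxyl rotamer (lactonisation) or through oxidation of the product. The fallback uses known chemistry only, sets out from 4 and returns at 19; ring A is then taken from a phloroglucinol and oxygenated afterwards.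
- The lithium enolate of 4 (LiN(SiMe3)2, THF, −78 °C) would be acylated at the lactone carbonyl of 5,7-bis(benzyloxy)-2,2-dimethyl-4H-1,3-benzodioxin-4-one F1 (from the commercial 5,7-dihydroxy acetonide, benzyl bromide and K2CO3).
- Loss of acetone would give the diketone 1-[2,4-bis(benzyloxy)-6-hydroxyphenyl]-2-(benzyloxy)-3-[3,4-bis(benzyloxy)phenyl]propane-1,3-dione F2.
- Acid (p-TsOH, PhMe, 80 °C) would cyclodehydrate it to 3,5,7-tris(benzyloxy)-2-[3,4-bis(benzyloxy)phenyl]-4H-chromen-4-one F3.
- N-Bromosuccinimide (2.1 equiv, DMF) would brominate both free positions of the activated ring A to 3,5,7-tris(benzyloxy)-2-[3,4-bis(benzyloxy)phenyl]-6,8-dibromo-4H-chromen-4-one F4.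
- NaOMe with CuBr in DMF–MeOH at 110 °C (Ullmann-type ether synthesis) would exchange both bromides to give 3,5,7-tris(benzyloxy)-2-[3,4-bis(benzyloxy)phenyl]-6,8-dimethoxy-4H-chromen-4-one F5.
- Hydrogenolysis (H2, Pd/C, EtOAc–MeOH) would give 19.

Step 5. The most likely failure is attack at the wrong carbonyl of 12, because the steric bias between methoxy and isopropoxy is modest and the small electronic difference may oppose it; this would transpose the O6 and O7 substituents. A second risk is β-elimination of the enolate oxygen from 13 if the exchange runs too warm. The fallback sets out from 9 and returns at 14; it makes the carbonyl to be attacked the only one.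
- Dimethyl squarate would be converted (HC(OMe)3, MeOH, cat. H2SO4) into its mono-ketal 2,3,4,4-tetramethoxycyclobut-2-en-1-one F6.
- Only the alkoxy group β to the remaining carbonyl can exchange by addition–elimination, so NaOi-Pr (cat.) in i-PrOH would give 2,4,4-trimethoxy-3-(propan-2-yloxy)cyclobut-2-en-1-one F7.
- Grignard 13, made from 9 as in step 5, would add to the single carbonyl to give racemic 3-(benzyloxy)-2-[3,4-bis(benzyloxy)phenyl]-5-[1-hydroxy-2,4,4-trimethoxy-3-(propan-2-yloxy)cyclobut-2-en-1-yl]-4H-pyran-4-one F8.
- Brief ketal hydrolysis (oxalic acid on wet silica, CH2Cl2, 0 °C) would return to 14 with the methoxy carbon next to the carbinol by construction.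

Step 3. The most likely failure is either no reaction at the weakly nucleophilic pyranone α-carbon or, under more forcing electrophilic conditions, iodination of ring B para to a benzyloxy group. The fallback sets out from 8 and returns at 9; it replaces electrophilic substitution by carbonyl-directed deprotonation. (2,2,6,6-Tetramethylpiperidin-1-yl)zinc chloride·LiCl (TMPZnCl·LiCl, THF, rt) would zincate the position beside the carbonyl to give {5-(benzyloxy)-6-[3,4-bis(benzyloxy)phenyl]-4-oxo-4H-pyran-3-yl}zinc chloride F9, and iodolysis with I2 would give 9.

Step 8. The most likely failure is over-reaction: chelation-assisted loss of the 6-O-methyl group next to the boron-bound O5 during the warming needed for the isopropyl ether, or C-benzylation of the electron-rich rings by untrapped benzyl cations. The fallback sets out from 18 and returns at 19; it separates the two cleavages into orthogonal operations. Hydrogenolysis (H2, Pd/C, EtOAc–MeOH) would first remove the three benzyl groups to give 3,5-dihydroxy-2-(3,4-dihydroxyphenyl)-6,8-dimethoxy-7-(propan-2-yloxy)-4H-chromen-4-one F10, and a short treatment with BCl3 (CH2Cl2, −78 → −20 °C) would then cleave only the isopropyl ether.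

## Further compounds

F1 | step 6 | 5,7-bis(benzyloxy)-2,2-dimethyl-4H-1,3-benzodioxin-4-one | CC1(C)OC(=O)c2c(OCc3ccccc3)cc(OCc3ccccc3)cc2O1
F2 | step 6 | 1-[2,4-bis(benzyloxy)-6-hydroxyphenyl]-2-(benzyloxy)-3-[3,4-bis(benzyloxy)phenyl]propane-1,3-dione (racemic, enolisable) | O=C(c1c(O)cc(OCc2ccccc2)cc1OCc1ccccc1)C(OCc1ccccc1)C(=O)c1ccc(OCc2ccccc2)c(OCc2ccccc2)c1
F3 | step 6 | 3,5,7-tris(benzyloxy)-2-[3,4-bis(benzyloxy)phenyl]-4H-chromen-4-one | O=c1c(OCc2ccccc2)c(-c2ccc(OCc3ccccc3)c(OCc3ccccc3)c2)oc2cc(OCc3ccccc3)cc(OCc3ccccc3)c12
F4 | step 6 | 3,5,7-tris(benzyloxy)-2-[3,4-bis(benzyloxy)phenyl]-6,8-dibromo-4H-chromen-4-one | O=c1c(OCc2ccccc2)c(-c2ccc(OCc3ccccc3)c(OCc3ccccc3)c2)oc2c(Br)c(OCc3ccccc3)c(Br)c(OCc3ccccc3)c12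
F5 | step 6 | 3,5,7-tris(benzyloxy)-2-[3,4-bis(benzyloxy)phenyl]-6,8-dimethoxy-4H-chromen-4-one | COc1c(OCc2ccccc2)c(OC)c2oc(-c3ccc(OCc4ccccc4)c(OCc4ccccc4)c3)c(OCc3ccccc3)c(=O)c2c1OCc1ccccc1
F6 | step 5 | 2,3,4,4-tetramethoxycyclobut-2-en-1-one | COC1=C(OC)C(OC)(OC)C1=O
F7 | step 5 | 2,4,4-trimethoxy-3-(propan-2-yloxy)cyclobut-2-en-1-one | COC1=C(OC(C)C)C(OC)(OC)C1=O
F8 | step 5 | racemic 3-(benzyloxy)-2-[3,4-bis(benzyloxy)phenyl]-5-[1-hydroxy-2,4,4-trimethoxy-3-(propan-2-yloxy)cyclobut-2-en-1-yl]-4H-pyran-4-one | COC1=C(OC(C)C)C(OC)(OC)C1(O)c1coc(-c2ccc(OCc3ccccc3)c(OCc3ccccc3)c2)c(OCc2ccccc2)c1=O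
F9 | step 3 | {5-(benzyloxy)-6-[3,4-bis(benzyloxy)phenyl]-4-oxo-4H-pyran-3-yl}zinc chloride | Cl[Zn]c1coc(-c2ccc(OCc3ccccc3)c(OCc3ccccc3)c2)c(OCc2ccccc2)c1=O
F10 | step 8 | 3,5-dihydroxy-2-(3,4-dihydroxyphenyl)-6,8-dimethoxy-7-(propan-2-yloxy)-4H-chromen-4-one | COc1c(OC(C)C)c(OC)c2oc(-c3ccc(O)c(O)c3)c(O)c(=O)c2c1O
A1 | alternative 1 | 2-(benzyloxy)-1-(2,4,6-trihydroxy-3,5-dimethoxyphenyl)ethan-1-one | COc1c(O)c(OC)c(O)c(C(=O)COCc2ccccc2)c1O
A2 | alternative 1 | methyl 8-(benzyloxy)-2,4-dimethoxy-3,5,7-trioxooctanoate (mixture of epimers, enolisable) | COC(=O)C(OC)C(=O)C(OC)C(=O)CC(=O)COCc1ccccc1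
A3 | alternative 2 | 3,5,7-tris(benzyloxy)-2-[3,4-bis(benzyloxy)phenyl]-6,8-dimethoxy-4H-chromen-4-one | COc1c(OCc2ccccc2)c(OC)c2oc(-c3ccc(OCc4ccccc4)c(OCc4ccccc4)c3)c(OCc3ccccc3)c(=O)c2c1OCc1ccccc1
A4 | alternative 2 | 5,7-bis(benzyloxy)-6,8-dimethoxy-2,2-dimethyl-4H-1,3-benzodioxin-4-one | COc1c(OCc2ccccc2)c(OC)c2OC(C)(C)OC(=O)c2c1OCc1ccccc1
A5 | alternative 3 | 7-(benzyloxy)-2-[3,4-bis(benzyloxy)phenyl]-6,8-dimethoxy-4-oxo-4H-chromen-5-yl trifluoromethanesulfonate | COc1c(OCc2ccccc2)c(OC)c2oc(-c3ccc(OCc4ccccc4)c(OCc4ccccc4)c3)cc(=O)c2c1OS(=O)(=O)C(F)(F)F
A6 | alternative 3 | 5-(benzyloxy)-4,6-dimethoxy-2-(trimethylsilyl)-1,3-phenylene bis(trifluoromethanesulfonate) | COc1c(OCc2ccccc2)c(OC)c(OS(=O)(=O)C(F)(F)F)c([Si](C)(C)C)c1OS(=O)(=O)C(F)(F)F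
A7 | alternative 3 | 3-[3,4-bis(benzyloxy)phenyl]prop-2-ynoic acid | OC(=O)C#Cc1ccc(OCc2ccccc2)c(OCc2ccccc2)c1
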